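**Strategy.** The cyclohexane ring (C1–C6) is disconnected at C1–C2 and C5–C6. An enantioselective, endo-selective [4+2] cycloaddition of an (E)-1-silyloxy-2-methylbutadiene (C2–C5) with methyl (Z)-4-oxopent-2-enoate (C6, C1) closes the ring and sets C1, C5 and C6 in one operation. It exploits the all-cis array of the C5 oxygen, the C6 oxygen and the C1 carbon substituent that flanks the C3=C4(Me) unit. The acetyl group is a latent C6 oxygen and the ester is the root of the C7–C11 chain. C2–OH and the C3–C4 oxirane follow from the ring alkene, and C8/C10 from an aldol–Evans–Tishchenko pair.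

Key step: step 4

Numbering: ring atoms C1–C6 and chain atoms C7–C11 are numbered as in the target (C1 bears the chain, C4 the methyl), also in the names; "upper face" is the face of the C1, C5 and C6 substituents.

Assumption: the facial sense of the oxazaborolidinium catalyst is assigned from the usual α-C–H···O binding model of enones, which points to the (R)-configured catalyst; the (S)-catalyst is the direct substitute if the first run shows the opposite sense.

**Step 1**
Reactants: 1 (E)-2-methylbut-2-enal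
Product: 2 (E)-1-(tert-butyldimethylsilyloxy)-2-methylbuta-1,3-diene
Conditions: TBSOTf, Et3N, Et2O, 0 °C → rt
Reagents that add atoms: tert-butyldimethylsilyl trifluoromethanesulfonate, CC(C)(C)[Si](C)(C)OS(=O)(=O)C(F)(F)F
Why: O-silylation of the enal and γ-deprotonation of the C4 methyl by Et3N (vinylogous silyl enol ether formation) should give the 1-silyloxydiene, the (1E) isomer with oxygen trans to the vinyl group being favoured and the only one able to react in step 4.

**Step 2**
Reactants: 3 2-methylfuran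
Product: 5 5-hydroxy-5-methylfuran-2(5H)-one, via (Z)-4-oxopent-2-enal 4 (not isolated)
Conditions: NBS, NaHCO3, acetone/H2O, −20 °C; then NaClO2, NaH2PO4, 2-methylbut-2-ene, t-BuOH/H2O, 0 °C
Reagents that add atoms: water, O; sodium chlorite, [Na+].[O-]Cl=O
Why: Oxidative furan ring opening (bromination, hydration, loss of HBr) gives the cis-enedicarbonyl compound, Pinnick oxidation takes its aldehyde to the acid, and closure to the hydroxybutenolide (ring tautomer of (Z)-4-oxopent-2-enoic acid) locks the Z geometry.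

**Step 3**
Reactants: 5 5-hydroxy-5-methylfuran-2(5H)-one
Product: 6 methyl (Z)-4-oxopent-2-enoate
Conditions: MeI, K2CO3, acetone, 0 °C → rt, dark
Reagents that add atoms: iodomethane, CI
Why: Under base the ring-opened carboxylate is the nucleophile, so SN2 O-methylation (carboxylate alkylation) should give the open-chain ester with the cis alkene intact.

**Step 4**
Reactants: 2 (E)-1-(tert-butyldimethylsilyloxy)-2-methylbuta-1,3-diene; 6 methyl (Z)-4-oxopent-2-enoate
Product: 7 methyl (1S,5S,6S)-6-acetyl-5-(tert-butyldimethylsilyloxy)-4-methylcyclohex-3-ene-1-carboxylate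
Conditions: (R)-3,3-diphenyl-1-(o-tolyl)tetrahydro-1H,3H-pyrrolo[1,2-c][1,3,2]oxazaborole (20 mol%), Tf2NH (18 mol%), CH2Cl2, −78 °C
Reagents that add atoms: none
Why: This is a Lewis acid-catalysed normal-demand Diels–Alder reaction in which the N-protonated oxazaborolidine binds the ketone of 6 and a concerted, asynchronous [4+2] addition joins the unsubstituted diene terminus C2 to the β-carbon C1 and the oxygen-bearing terminus C5 to the acetyl-bearing carbon C6. The closest known reaction type is the oxazaborolidinium-catalysed cycloaddition of silyloxydienes with acrylates, enones and quinones. The ring C1–C6 closes by suprafacial addition on both components, a thermally allowed [π4s+π2s] process. C1 and C6 keep the cis relationship of the (Z)-alkene, the endo orientation of both carbonyl groups toward the (E)-diene puts the C5 silyloxy group on the same face, and the absolute sense comes from the catalyst, whose aryl groups screen one face of the bound dienophile. The step needs ortho regiochemistry, endo topology and one enantioface: the silyloxy group outweighs the C4 methyl in polarising the diene, the bound ketone outweighs the ester in the dienophile, and the cis-diacyl alkene at low temperature reacts endo.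

**Step 5**
Reactants: 7 methyl (1S,5S,6S)-6-acetyl-5-(tert-butyldimethylsilyloxy)-4-methylcyclohex-3-ene-1-carboxylate
Product: 9 methyl (1S,3S,4S,5S,6S)-6-acetoxy-5-(tert-butyldimethylsilyloxy)-3,4-epoxy-4-methylcyclohexane-1-carboxylate, via epoxy ketone 8 (not isolated)
Conditions: mCPBA (3 equiv), NaHCO3, CH2Cl2, 0 °C → rt
Reagents that add atoms: 3-chloroperbenzoic acid, OOC(=O)c1cccc(Cl)c1
Why: Prilezhaev epoxidation of the trisubstituted alkene should occur first, on the face opposite the three cis substituents, and the slower Baeyer–Villiger oxidation then inserts oxygen between C6 and the acetyl carbon with migration of the secondary ring carbon and retention at C6.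

**Step 6**
Reactants: 9 methyl (1S,3S,4S,5S,6S)-6-acetoxy-5-(tert-butyldimethylsilyloxy)-3,4-epoxy-4-methylcyclohexane-1-carboxylate
Product: 10 2-[(1S,3S,4S,5S,6S)-5-(tert-butyldimethylsilyloxy)-3,4-epoxy-6-hydroxy-4-methylcyclohexyl]propan-2-ol
Conditions: MeLi (6 equiv), CeCl3, THF, −78 °C; aq. NH4Cl
Reagents that add atoms: methyllithium, [Li]C
Why: The organocerium reagent adds twice to the methyl ester to give the tertiary carbinol and cleaves the acetate, while its low basicity avoids enolisation at C1 and β-elimination of the C6 oxygen (ester to tertiary alcohol by organocerium addition).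

**Step 7**
Reactants: 10 2-[(1S,3S,4S,5S,6S)-5-(tert-butyldimethylsilyloxy)-3,4-epoxy-6-hydroxy-4-methylcyclohexyl]propan-2-ol
Product: 11 (1S,3S,4S,5S,6S)-5-(tert-butyldimethylsilyloxy)-3,4-epoxy-1-(2-hydroxypropan-2-yl)-4-methylcyclohex-6-yl 2-methylpropanoate
Conditions: i-PrCOCl, pyridine, DMAP (cat.), CH2Cl2, 0 °C → rt
Reagents that add atoms: isobutyryl chloride, CC(C)C(Cl)=O
Why: DMAP-catalysed acylation should take place at the secondary C6 hydroxyl only, the tertiary C7 hydroxyl being inert under these conditions.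

**Step 8**
Reactants: 11 (1S,3S,4S,5S,6S)-5-(tert-butyldimethylsilyloxy)-3,4-epoxy-1-(2-hydroxypropan-2-yl)-4-methylcyclohex-6-yl 2-methylpropanoate
Product: 12 (1R,3S,4S,5S,6S)-5-(tert-butyldimethylsilyloxy)-3,4-epoxy-4-methyl-1-(prop-1-en-2-yl)cyclohex-6-yl 2-methylpropanoate
Conditions: Burgess reagent (methyl N-(triethylammoniosulfonyl)carbamate), toluene, 60 °C
Reagents that add atoms: none
Why: syn-Elimination of the tertiary sulfamate (Burgess dehydration) should remove a methyl hydrogen in preference to the hindered C1–H flanked by C2 and the acylated C6, giving the isopropenyl group under neutral conditions that spare the oxirane.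

**Step 9**
Reactants: 12 (1R,3S,4S,5S,6S)-5-(tert-butyldimethylsilyloxy)-3,4-epoxy-4-methyl-1-(prop-1-en-2-yl)cyclohex-6-yl 2-methylpropanoate
Product: 14 (1R,4S,5S,6S)-5-(tert-butyldimethylsilyloxy)-4-hydroxy-4-methyl-1-(prop-1-en-2-yl)cyclohex-2-en-6-yl 2-methylpropanoate, via hydroxy selenide 13 (not isolated)
Conditions: (PhSe)2, NaBH4, EtOH, 60–78 °C; then THF, pyridine, 30% H2O2, 0 °C → rt
Reagents that add atoms: none
Why: In this epoxide-to-allylic-alcohol isomerisation, benzeneselenolate opens the oxirane by SN2 at the secondary C3 (inversion, oxygen stays on C4 on the lower face) and the derived selenoxide undergoes syn-elimination toward C2, the only neighbour with hydrogen, to give the C2=C3 alkene and the tertiary C4 alcohol; the opening is not trans-diaxial in the preferred chair, hence the elevated temperature on a substrate that tolerates it.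

**Step 10**
Reactants: 14 (1R,4S,5S,6S)-5-(tert-butyldimethylsilyloxy)-4-hydroxy-4-methyl-1-(prop-1-en-2-yl)cyclohex-2-en-6-yl 2-methylpropanoate
Product: 15 (1R,4S,5S,6S)-4,5-dihydroxy-4-methyl-1-(prop-1-en-2-yl)cyclohex-2-en-6-yl 2-methylpropanoate
Conditions: HF·pyridine, pyridine, THF, 0 °C → rt
Reagents that add atoms: none
Why: Buffered fluoride desilylation frees the C5 hydroxyl without base, so the neighbouring C6 isobutyrate should not migrate and the tertiary allylic alcohol should not ionise.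

**Step 11**
Reactants: 15 (1R,4S,5S,6S)-4,5-dihydroxy-4-methyl-1-(prop-1-en-2-yl)cyclohex-2-en-6-yl 2-methylpropanoate
Product: 16 (1R,4S,5S,6S)-5-acetoxy-4-hydroxy-4-methyl-1-(prop-1-en-2-yl)cyclohex-2-en-6-yl 2-methylpropanoate
Conditions: Ac2O, pyridine, DMAP (cat.), CH2Cl2, 0 °C
Reagents that add atoms: acetic anhydride, CC(=O)OC(C)=O
Why: Acetylation should occur at the only secondary hydroxyl (C5), placing the acetate before any C2 hydroxyl exists, while the tertiary allylic C4 hydroxyl stays free.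

**Step 12**
Reactants: 16 (1R,4S,5S,6S)-5-acetoxy-4-hydroxy-4-methyl-1-(prop-1-en-2-yl)cyclohex-2-en-6-yl 2-methylpropanoate
Product: 17 (1S,2R,5R,6S)-5-acetoxy-2-hydroxy-4-methyl-1-(prop-1-en-2-yl)cyclohex-3-en-6-yl 2-methylpropanoate
Conditions: Ph3SiOReO3 (5 mol%), Et2O, −20 → 0 °C
Reagents that add atoms: none
Why: The rhenium-oxo-catalysed 1,3-transposition of the allylic alcohol runs through a cyclic perrhenate ester ([3,3]-sigmatropic shift) that moves the hydroxyl from C4 to C2 across the same lower face, so C2 is set trans to the C1 substituent, and it is driven by the trisubstituted C3=C4 alkene and the less hindered secondary alcohol.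

**Step 13**
Reactants: 17 (1S,2R,5R,6S)-5-acetoxy-2-hydroxy-4-methyl-1-(prop-1-en-2-yl)cyclohex-3-en-6-yl 2-methylpropanoate
Product: 18 (1S,2S,3S,4S,5S,6S)-5-acetoxy-3,4-epoxy-2-hydroxy-4-methyl-1-(prop-1-en-2-yl)cyclohex-6-yl 2-methylpropanoate
Conditions: VO(acac)2 (5 mol%), t-BuOOH, CH2Cl2, 0 °C → rt
Reagents that add atoms: tert-butyl hydroperoxide, CC(C)(C)OO
Why: In this vanadium-catalysed hydroxyl-directed epoxidation the C2 alkoxide on the metal delivers the peroxide oxygen to C3=C4 on its own face, cis to the C2 hydroxyl and anti to the C5 acetate, while the homoallylic 1,1-disubstituted isopropenyl alkene reacts far more slowly.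

**Step 14**
Reactants: 18 (1S,2S,3S,4S,5S,6S)-5-acetoxy-3,4-epoxy-2-hydroxy-4-methyl-1-(prop-1-en-2-yl)cyclohex-6-yl 2-methylpropanoate
Product: 19 (1R,2S,3S,4S,5S,6S)-5-acetoxy-3,4-epoxy-4-methyl-1-(prop-1-en-2-yl)-2-(triethylsilyloxy)cyclohex-6-yl 2-methylpropanoate
Conditions: TESCl, imidazole, DMAP (cat.), DMF, rt
Reagents that add atoms: chlorotriethylsilane, CC[Si](Cl)(CC)CC
Why: Silylation masks the secondary C2 hydroxyl for the allylic oxidation, aldol and acylation steps, and the ether is cleaved together with the C11 ether in the last step.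

**Step 15**
Reactants: 19 (1R,2S,3S,4S,5S,6S)-5-acetoxy-3,4-epoxy-4-methyl-1-(prop-1-en-2-yl)-2-(triethylsilyloxy)cyclohex-6-yl 2-methylpropanoate
Product: 21 (1R,2S,3S,4S,5S,6S)-5-acetoxy-3,4-epoxy-4-methyl-1-(3-oxoprop-1-en-2-yl)-2-(triethylsilyloxy)cyclohex-6-yl 2-methylpropanoate, via allylic alcohol 20 (not isolated)
Conditions: SeO2 (cat.), t-BuOOH, CH2Cl2, rt; then MnO2, CH2Cl2, rt
Reagents that add atoms: tert-butyl hydroperoxide, CC(C)(C)OO (oxygen passed on through selenium dioxide, O=[Se]=O)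
Why: Allylic oxidation by ene reaction and [2,3]-sigmatropic shift of the allylseleninic acid should functionalise the isopropenyl methyl, because the alternative C1–H is hindered and deactivated by the oxygenated C2 and C6 and the ring has no other alkene, and MnO2 takes the primary allylic alcohol on to the enal.

**Step 16**
Reactants: 22 3-hydroxy-3-methylbutan-2-one
Product: 23 3-methyl-3-(triethylsilyloxy)butan-2-one
Conditions: TESOTf, 2,6-lutidine, CH2Cl2, −78 → 0 °C
Reagents that add atoms: triethylsilyl trifluoromethanesulfonate, CC[Si](CC)(CC)OS(=O)(=O)C(F)(F)F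
Why: Silyl triflate silylation of the tertiary hydroxyl masks it for boron enolate formation.

**Step 17**
Reactants: 21 (1R,2S,3S,4S,5S,6S)-5-acetoxy-3,4-epoxy-4-methyl-1-(3-oxoprop-1-en-2-yl)-2-(triethylsilyloxy)cyclohex-6-yl 2-methylpropanoate; 23 3-methyl-3-(triethylsilyloxy)butan-2-one
Product: 25 (1R,2S,3S,4S,5S,6S)-5-acetoxy-3,4-epoxy-1-[(3S)-3-hydroxy-6-methyl-5-oxo-6-(triethylsilyloxy)hept-1-en-2-yl]-4-methyl-2-(triethylsilyloxy)cyclohex-6-yl 2-methylpropanoate, via enol diisopinocampheylborinate 24 (not isolated)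
Conditions: 23, Ipc2BCl (enantiomer giving the (S)-alcohol at C8), Et3N, Et2O, 0 °C; then 21, −78 → −20 °C; then pH 7 buffer, MeOH, 30% H2O2, 0 °C
Reagents that add atoms: none
Why: In this diisopinocampheylboron-mediated aldol reaction the methyl ketone is enolised on its only enolisable side and the chiral enol borinate adds to the enal through a cyclic transition state, the isopinocampheyl ligands directing attack to the Si face of the aldehyde to set C8 as S under reagent control.

**Step 18**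
Reactants: 25 (1R,2S,3S,4S,5S,6S)-5-acetoxy-3,4-epoxy-1-[(3S)-3-hydroxy-6-methyl-5-oxo-6-(triethylsilyloxy)hept-1-en-2-yl]-4-methyl-2-(triethylsilyloxy)cyclohex-6-yl 2-methylpropanoate
Product: 26 (1R,2S,3S,4S,5S,6S)-5-acetoxy-3,4-epoxy-1-[(3S,5S)-5-hydroxy-6-methyl-3-(2-methylpropanoyloxy)-6-(triethylsilyloxy)hept-1-en-2-yl]-4-methyl-2-(triethylsilyloxy)cyclohex-6-yl 2-methylpropanoate
Conditions: SmI2 (30 mol%), i-PrCHO (6 equiv), THF, −10 °C
Reagents that add atoms: isobutyraldehyde, CC(C)C=O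
Why: In the Evans–Tishchenko reduction the hemiacetal of the C8 hydroxyl and isobutyraldehyde, held on trivalent samarium, transfers hydride intramolecularly to the C10 ketone through a chair transition state, giving the 1,3-anti C10 alcohol (S) and leaving the isobutyrate on the C8 oxygen.

**Step 19**
Reactants: 26 (1R,2S,3S,4S,5S,6S)-5-acetoxy-3,4-epoxy-1-[(3S,5S)-5-hydroxy-6-methyl-3-(2-methylpropanoyloxy)-6-(triethylsilyloxy)hept-1-en-2-yl]-4-methyl-2-(triethylsilyloxy)cyclohex-6-yl 2-methylpropanoate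
Product: 27 (1R,2S,3S,4S,5S,6S)-5-acetoxy-3,4-epoxy-4-methyl-1-[(3S,5S)-6-methyl-3,5-bis(2-methylpropanoyloxy)-6-(triethylsilyloxy)hept-1-en-2-yl]-2-(triethylsilyloxy)cyclohex-6-yl 2-methylpropanoate
Conditions: i-PrCOCl, pyridine, DMAP, CH2Cl2, rt → 40 °C
Reagents that add atoms: isobutyryl chloride, CC(C)C(Cl)=O
Why: DMAP-catalysed acylation of the only free hydroxyl (C10) should proceed without touching the silyl ethers or the oxirane.

**Step 20**
Reactants: 27 (1R,2S,3S,4S,5S,6S)-5-acetoxy-3,4-epoxy-4-methyl-1-[(3S,5S)-6-methyl-3,5-bis(2-methylpropanoyloxy)-6-(triethylsilyloxy)hept-1-en-2-yl]-2-(triethylsilyloxy)cyclohex-6-yl 2-methylpropanoate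
Product: 28 (1S,2S,3S,4S,5S,6S)-5-acetoxy-3,4-epoxy-2-hydroxy-1-[(3S,5S)-6-hydroxy-6-methyl-3,5-bis(2-methylpropanoyloxy)hept-1-en-2-yl]-4-methylcyclohex-6-yl 2-methylpropanoate (CNP0324717.1)
Conditions: HF·pyridine, pyridine, THF, 0 °C → rt
Reagents that add atoms: none
Why: Buffered fluoride cleavage of the two triethylsilyl ethers should release the C2 and C11 hydroxyls while sparing the trisubstituted oxirane and the esters, and no acyl shift is expected because C2 has no neighbouring ester and C11 is tertiary.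

**Compound list**

1 | (E)-2-methylbut-2-enal | C/C=C(\C)C=O | starting material
2 | (E)-1-(tert-butyldimethylsilyloxy)-2-methylbuta-1,3-diene | C=C/C(C)=C/O[Si](C)(C)C(C)(C)C | intermediate
3 | 2-methylfuran | Cc1ccco1 | starting material
4 | (Z)-4-oxopent-2-enal | CC(=O)/C=C\C=O | intermediate
5 | 5-hydroxy-5-methylfuran-2(5H)-one (ring tautomer of (Z)-4-oxopent-2-enoic acid, racemic at the hemiketal carbon) | CC1(O)C=CC(=O)O1 | intermediate
6 | methyl (Z)-4-oxopent-2-enoate | CC(=O)/C=C\C(=O)OC | intermediate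
7 | methyl (1S,5S,6S)-6-acetyl-5-(tert-butyldimethylsilyloxy)-4-methylcyclohex-3-ene-1-carboxylate | COC(=O)[C@H]1CC=C(C)[C@@H](O[Si](C)(C)C(C)(C)C)[C@H]1C(C)=O | intermediate
8 | methyl (1S,3S,4S,5S,6S)-6-acetyl-5-(tert-butyldimethylsilyloxy)-3,4-epoxy-4-methylcyclohexane-1-carboxylate | COC(=O)[C@H]1C[C@@H]2O[C@]2(C)[C@@H](O[Si](C)(C)C(C)(C)C)[C@H]1C(C)=O | intermediate
9 | methyl (1S,3S,4S,5S,6S)-6-acetoxy-5-(tert-butyldimethylsilyloxy)-3,4-epoxy-4-methylcyclohexane-1-carboxylate | COC(=O)[C@H]1C[C@@H]2O[C@]2(C)[C@@H](O[Si](C)(C)C(C)(C)C)[C@H]1OC(C)=O | intermediate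
10 | 2-[(1S,3S,4S,5S,6S)-5-(tert-butyldimethylsilyloxy)-3,4-epoxy-6-hydroxy-4-methylcyclohexyl]propan-2-ol | CC(C)(O)[C@H]1C[C@@H]2O[C@]2(C)[C@@H](O[Si](C)(C)C(C)(C)C)[C@H]1O | intermediate
11 | (1S,3S,4S,5S,6S)-5-(tert-butyldimethylsilyloxy)-3,4-epoxy-1-(2-hydroxypropan-2-yl)-4-methylcyclohex-6-yl 2-methylpropanoate | CC(C)(O)[C@H]1C[C@@H]2O[C@]2(C)[C@@H](O[Si](C)(C)C(C)(C)C)[C@H]1OC(=O)C(C)C | intermediate
12 | (1R,3S,4S,5S,6S)-5-(tert-butyldimethylsilyloxy)-3,4-epoxy-4-methyl-1-(prop-1-en-2-yl)cyclohex-6-yl 2-methylpropanoate | C=C(C)[C@H]1C[C@@H]2O[C@]2(C)[C@@H](O[Si](C)(C)C(C)(C)C)[C@H]1OC(=O)C(C)C | intermediate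
13 | (1R,3R,4R,5S,6S)-5-(tert-butyldimethylsilyloxy)-4-hydroxy-4-methyl-3-(phenylselanyl)-1-(prop-1-en-2-yl)cyclohex-6-yl 2-methylpropanoate | C=C(C)[C@H]1C[C@@H]([Se]c2ccccc2)[C@](C)(O)[C@@H](O[Si](C)(C)C(C)(C)C)[C@H]1OC(=O)C(C)C | intermediate
14 | (1R,4S,5S,6S)-5-(tert-butyldimethylsilyloxy)-4-hydroxy-4-methyl-1-(prop-1-en-2-yl)cyclohex-2-en-6-yl 2-methylpropanoate | C=C(C)[C@H]1C=C[C@](C)(O)[C@@H](O[Si](C)(C)C(C)(C)C)[C@H]1OC(=O)C(C)C | intermediate
15 | (1R,4S,5S,6S)-4,5-dihydroxy-4-methyl-1-(prop-1-en-2-yl)cyclohex-2-en-6-yl 2-methylpropanoate | C=C(C)[C@H]1C=C[C@](C)(O)[C@@H](O)[C@H]1OC(=O)C(C)C | intermediate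
16 | (1R,4S,5S,6S)-5-acetoxy-4-hydroxy-4-methyl-1-(prop-1-en-2-yl)cyclohex-2-en-6-yl 2-methylpropanoate | C=C(C)[C@H]1C=C[C@](C)(O)[C@@H](OC(C)=O)[C@H]1OC(=O)C(C)C | intermediate
17 | (1S,2R,5R,6S)-5-acetoxy-2-hydroxy-4-methyl-1-(prop-1-en-2-yl)cyclohex-3-en-6-yl 2-methylpropanoate | C=C(C)[C@H]1[C@H](O)C=C(C)[C@@H](OC(C)=O)[C@H]1OC(=O)C(C)C | intermediate
18 | (1S,2S,3S,4S,5S,6S)-5-acetoxy-3,4-epoxy-2-hydroxy-4-methyl-1-(prop-1-en-2-yl)cyclohex-6-yl 2-methylpropanoate | C=C(C)[C@H]1[C@H](O)[C@@H]2O[C@]2(C)[C@@H](OC(C)=O)[C@H]1OC(=O)C(C)C | intermediate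
19 | (1R,2S,3S,4S,5S,6S)-5-acetoxy-3,4-epoxy-4-methyl-1-(prop-1-en-2-yl)-2-(triethylsilyloxy)cyclohex-6-yl 2-methylpropanoate | C=C(C)[C@H]1[C@H](O[Si](CC)(CC)CC)[C@@H]2O[C@]2(C)[C@@H](OC(C)=O)[C@H]1OC(=O)C(C)C | intermediate
20 | (1R,2S,3S,4S,5S,6S)-5-acetoxy-3,4-epoxy-1-(3-hydroxyprop-1-en-2-yl)-4-methyl-2-(triethylsilyloxy)cyclohex-6-yl 2-methylpropanoate | C=C(CO)[C@H]1[C@H](O[Si](CC)(CC)CC)[C@@H]2O[C@]2(C)[C@@H](OC(C)=O)[C@H]1OC(=O)C(C)C | intermediate
21 | (1R,2S,3S,4S,5S,6S)-5-acetoxy-3,4-epoxy-4-methyl-1-(3-oxoprop-1-en-2-yl)-2-(triethylsilyloxy)cyclohex-6-yl 2-methylpropanoate | C=C(C=O)[C@H]1[C@H](O[Si](CC)(CC)CC)[C@@H]2O[C@]2(C)[C@@H](OC(C)=O)[C@H]1OC(=O)C(C)C | intermediate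
22 | 3-hydroxy-3-methylbutan-2-one | CC(=O)C(C)(C)O | starting material
23 | 3-methyl-3-(triethylsilyloxy)butan-2-one | CC(=O)C(C)(C)O[Si](CC)(CC)CC | intermediate
24 | enol diisopinocampheylborinate of 23 (isopinocampheyl groups of a single hand, stereochemistry not shown) | C=C(OB(C1CC2CC(C2(C)C)C1C)C1CC2CC(C2(C)C)C1C)C(C)(C)O[Si](CC)(CC)CC | intermediate
25 | (1R,2S,3S,4S,5S,6S)-5-acetoxy-3,4-epoxy-1-[(3S)-3-hydroxy-6-methyl-5-oxo-6-(triethylsilyloxy)hept-1-en-2-yl]-4-methyl-2-(triethylsilyloxy)cyclohex-6-yl 2-methylpropanoate | C=C([C@H]1[C@H](O[Si](CC)(CC)CC)[C@@H]2O[C@]2(C)[C@@H](OC(C)=O)[C@H]1OC(=O)C(C)C)[C@H](CC(=O)C(C)(C)O[Si](CC)(CC)CC)O | intermediate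
26 | (1R,2S,3S,4S,5S,6S)-5-acetoxy-3,4-epoxy-1-[(3S,5S)-5-hydroxy-6-methyl-3-(2-methylpropanoyloxy)-6-(triethylsilyloxy)hept-1-en-2-yl]-4-methyl-2-(triethylsilyloxy)cyclohex-6-yl 2-methylpropanoate | C=C([C@H]1[C@H](O[Si](CC)(CC)CC)[C@@H]2O[C@]2(C)[C@@H](OC(C)=O)[C@H]1OC(=O)C(C)C)[C@H](C[C@H](O)C(C)(C)O[Si](CC)(CC)CC)OC(=O)C(C)C | intermediate
27 | (1R,2S,3S,4S,5S,6S)-5-acetoxy-3,4-epoxy-4-methyl-1-[(3S,5S)-6-methyl-3,5-bis(2-methylpropanoyloxy)-6-(triethylsilyloxy)hept-1-en-2-yl]-2-(triethylsilyloxy)cyclohex-6-yl 2-methylpropanoate | C=C([C@H]1[C@H](O[Si](CC)(CC)CC)[C@@H]2O[C@]2(C)[C@@H](OC(C)=O)[C@H]1OC(=O)C(C)C)[C@H](C[C@H](OC(=O)C(C)C)C(C)(C)O[Si](CC)(CC)CC)OC(=O)C(C)C | intermediate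
28 | (1S,2S,3S,4S,5S,6S)-5-acetoxy-3,4-epoxy-2-hydroxy-1-[(3S,5S)-6-hydroxy-6-methyl-3,5-bis(2-methylpropanoyloxy)hept-1-en-2-yl]-4-methylcyclohex-6-yl 2-methylpropanoate (CNP0324717.1) | C=C([C@H]1[C@H](O)[C@@H]2O[C@]2(C)[C@@H](OC(C)=O)[C@H]1OC(=O)C(C)C)[C@H](C[C@H](OC(=O)C(C)C)C(C)(C)O)OC(=O)C(C)C | target

**Step count.** Total: 20 steps. Longest linear sequence: 18 steps (steps 2–15 and 17–20, from 2-methylfuran).

**Steps most likely to fail**

1. Step 9 (oxirane to allylic alcohol). The selenolate has to attack C3 from the upper face, which cannot be trans-diaxial unless the C1 and C5 substituents both turn axial, so the opening may stall or the C6 ester may solvolyse under forcing conditions. Fallback, from 12: the oxirane is inverted first so that the same nucleophile attacks from the open lower face. Dilute HClO4 in THF/H2O should open 12 at the tertiary C4 from the upper face to the trans-diaxial 3,4-diol F1. PPh3/DIAD cyclodehydration then closes it to the upper-face oxirane F2. PhSeNa opens F2 trans-diaxially at C3 to the hydroxy selenide F3, and H2O2 gives the C4-epimeric tertiary allylic alcohol F4. Desilylation gives the C5 alcohol F5 and acetylation the C5 acetate F6. The same rhenium-catalysed transposition then leads to the C2-epimeric allylic alcohol F7. Mitsunobu inversion with chloroacetic acid (PPh3, DIAD) gives the chloroacetate F8, and thiourea/NaHCO3 in EtOH removes the chloroacetyl group selectively, returning to 17.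

2. Step 12 (1,3-transposition). The perrhenate shift may stop at an unfavourable equilibrium, or ionisation to an allyl cation may erode the face-to-face transfer or cause elimination. Fallback, from 16: Babler–Dauben oxidative transposition with pyridinium chlorochromate (NaOAc, CH2Cl2) gives the enone F9, which is reduced under Luche conditions (NaBH4, CeCl3, MeOH, −78 °C). Hydride delivered to the upper face gives 17 directly. Attack on the lower face, which the axial C6 acyloxy group makes likely, gives the C2-epimeric alcohol F7, which is inverted through the chloroacetate F8 and deacylated with thiourea as above, returning to 17.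

3. Step 4 (key cycloaddition). Enantiofacial selectivity may be insufficient or opposite, or the acid may destroy the silyl dienol ether before it reacts. Fallback, from 5: covalent auxiliary control replaces catalyst control. Carboxylate alkylation of 5 with ethyl (S)-2-bromopropanoate (K2CO3, DMF, inversion) gives the lactate ester dienophile F10. Cycloaddition with 2 (Me2AlCl, CH2Cl2, −78 °C, or toluene, 60 °C) gives the all-cis adduct F11, separated from its ring diastereomer by chromatography. mCPBA then gives the epoxy acetate F13 by way of the epoxy ketone F12, and MeLi/CeCl3 removes the auxiliary in the same operation that builds the carbinol, returning to 10.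

**Further compounds**

F1 | step 9 | trans-diaxial diol from 12: C3 hydroxyl on the lower face, C4 hydroxyl on the upper face | C=C(C)[C@H]1C[C@H](O)[C@@](C)(O)[C@@H](O[Si](C)(C)C(C)(C)C)[C@H]1OC(=O)C(C)C
F2 | step 9 | upper-face 3,4-oxirane (C3,C4-diastereomer of 12) | C=C(C)[C@H]1C[C@H]2O[C@@]2(C)[C@@H](O[Si](C)(C)C(C)(C)C)[C@H]1OC(=O)C(C)C
F3 | step 9 | hydroxy selenide: C3 phenylselanyl on the lower face, C4 hydroxyl on the upper face | C=C(C)[C@H]1C[C@H]([Se]c2ccccc2)[C@@](C)(O)[C@@H](O[Si](C)(C)C(C)(C)C)[C@H]1OC(=O)C(C)C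
F4 | step 9 | C4 epimer of 14 | C=C(C)[C@H]1C=C[C@@](C)(O)[C@@H](O[Si](C)(C)C(C)(C)C)[C@H]1OC(=O)C(C)C
F5 | step 9 | C4 epimer of 15 | C=C(C)[C@H]1C=C[C@@](C)(O)[C@@H](O)[C@H]1OC(=O)C(C)C
F6 | step 9 | C4 epimer of 16 | C=C(C)[C@H]1C=C[C@@](C)(O)[C@@H](OC(C)=O)[C@H]1OC(=O)C(C)C
F7 | step 9 | C2 epimer of 17 (C2 hydroxyl on the upper face) | C=C(C)[C@H]1[C@@H](O)C=C(C)[C@@H](OC(C)=O)[C@H]1OC(=O)C(C)C
F8 | step 9 | C2 chloroacetate of 17 | C=C(C)[C@H]1[C@H](OC(=O)CCl)C=C(C)[C@@H](OC(C)=O)[C@H]1OC(=O)C(C)C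
F9 | step 12 | enone: 5-acetoxy-4-methyl-2-oxo-1-(prop-1-en-2-yl)cyclohex-3-en-6-yl 2-methylpropanoate with the C1, C5, C6 configuration of 16 | C=C(C)[C@H]1C(=O)C=C(C)[C@@H](OC(C)=O)[C@H]1OC(=O)C(C)C
F10 | step 4 | (R)-1-ethoxy-1-oxopropan-2-yl (Z)-4-oxopent-2-enoate | CC(=O)/C=C\C(=O)O[C@H](C)C(=O)OCC
F11 | step 4 | (R)-1-ethoxy-1-oxopropan-2-yl ester analogue of 7 | CCOC(=O)[C@@H](C)OC(=O)[C@H]1CC=C(C)[C@@H](O[Si](C)(C)C(C)(C)C)[C@H]1C(C)=O
F12 | step 4 | (R)-1-ethoxy-1-oxopropan-2-yl ester analogue of 8 | CCOC(=O)[C@@H](C)OC(=O)[C@H]1C[C@@H]2O[C@]2(C)[C@@H](O[Si](C)(C)C(C)(C)C)[C@H]1C(C)=O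
F13 | step 4 | (R)-1-ethoxy-1-oxopropan-2-yl ester analogue of 9 | CCOC(=O)[C@@H](C)OC(=O)[C@H]1C[C@@H]2O[C@]2(C)[C@@H](O[Si](C)(C)C(C)(C)C)[C@H]1OC(C)=O
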